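**Retrosynthetic overview**
1. Target ⇐ removal of four MOM (methoxymethyl) ethers ⇐ Negishi methylation of an enol triflate ⇐ 2-prenyl-3-aroyl-4-arylcyclohexanone (2,3-cis, 3,4-trans).
2. That cyclohexanone ⇐ one-carbon ring expansion of a 2,3-trans cyclopentanone aldol: a prenyl-bearing lithium carbenoid adds to the C=O, the ring carbon carrying the side chain makes a 1,2-shift, and protonation of the resulting enolate sets the prenyl centre.
3. Cyclopentanone aldol ⇐ cyclopent-2-en-1-one + aryl nucleophile (Rh-catalysed asymmetric 1,4-addition) + 2,4,6-tris(MOM-oxy)benzaldehyde (aldol of the boron enolate).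
4. Aldehyde ⇐ 1,3-bis(MOM-oxy)benzene (C–H borylation/oxidation, MOM protection, ortho-lithiation/formylation); carbenoid precursor ⇐ prenyl bromide + CH2Br2.
5. Ring order: both benzene rings are bought; the five-membered ring (bought as the enone) becomes the six-membered ring by ring expansion; the ring alkene is made last.

Assumption: 1 and 9 are bought as their MOM ethers (both are catalogue compounds).

**Route**

Step 1
Reactants: 1 1,3-bis(methoxymethoxy)benzene
Product: 3 3,5-bis(methoxymethoxy)phenol, via arylboronate 2 (not isolated)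
Conditions: [Ir(OMe)(cod)]2 (1.5 mol %), 4,4'-di-tert-butyl-2,2'-bipyridine (3 mol %), B2pin2 (1.0 equiv), THF, 80 °C; then 2KHSO5·KHSO4·K2SO4, acetone/H2O, 23 °C, 10 min
Reagents that add atoms: bis(pinacolato)diboron CC1(C)OB(OC1(C)C)B1OC(C)(C)C(C)(C)O1 (boryl group of 2); potassium peroxymonosulfate [K+].[O-]S(=O)(=O)OO (phenol oxygen of 3)
Why: Iridium-catalysed aromatic C–H borylation is sterically controlled and takes the only C–H flanked by two hydrogens (C5), and the boronate is oxidised in the same flask to the phenol (one-pot C–H borylation/oxidation).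

Step 2
Reactants: 3 3,5-bis(methoxymethoxy)phenol
Product: 4 1,3,5-tris(methoxymethoxy)benzene
Conditions: MOMCl, i-Pr2NEt, CH2Cl2, 0 → 23 °C
Reagents that add atoms: chloromethyl methyl ether COCCl
Why: Base-mediated O-alkylation of the phenol (MOM ether formation) gives the symmetric tris-ether in which every ring C–H lies between two directing groups.

Step 3
Reactants: 4 1,3,5-tris(methoxymethoxy)benzene
Product: 6 2,4,6-tris(methoxymethoxy)benzaldehyde, via aryllithium 5 (not isolated)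
Conditions: n-BuLi, THF, 0 °C; DMF, 0 → 23 °C; H2O
Reagents that add atoms: n-butyllithium [Li]CCCC (lithium of 5); N,N-dimethylformamide CN(C)C=O (formyl group)
Why: Directed ortho-metalation between two OMOM groups (all three ring positions are equivalent) followed by formylation of the aryllithium with DMF.

Step 4
Reactants: 7 1-bromo-3-methylbut-2-ene (prenyl bromide)
Product: 8 5,5-dibromo-2-methylpent-2-ene
Conditions: CH2Br2, LiN(i-Pr)2, THF/Et2O, −100 °C; then 7, DMPU, −100 → −60 °C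
Reagents that add atoms: dibromomethane BrCBr
Why: Dibromomethyllithium, formed by deprotonation of CH2Br2 below −95 °C, is alkylated at the primary allylic carbon in an SN2 reaction (α-halo carbanion alkylation) to give the gem-dibromide that carries the future prenyl-bearing ring carbon.

Step 5
Reactants: 9 1-bromo-4-(methoxymethoxy)benzene; 10 cyclopent-2-en-1-one; 6 2,4,6-tris(methoxymethoxy)benzaldehyde
Product: 14 (2R,3R)-2-{hydroxy[2,4,6-tris(methoxymethoxy)phenyl]methyl}-3-[4-(methoxymethoxy)phenyl]cyclopentan-1-one, via aryl Grignard 11 (not isolated), via B-aryl-9-BBN 12 (not isolated), via boron enolate 13 (not isolated)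
Conditions: Mg, THF, 23 °C; 9-methoxy-9-BBN, THF then hexane, filter; 10, [Rh(OMe)(cod)]2 (1.5 mol %), (R)-BINAP (3.3 mol %), toluene, 80 °C; then 6, −78 → 0 °C; H2O
Reagents that add atoms: magnesium [Mg] (in 11); 9-methoxy-9-borabicyclo[3.3.1]nonane COB1C2CCCC1CCC2 (borane unit of 12 and 13); 14 itself takes only hydrogen from the water work-up
Why: Rhodium/(R)-BINAP-catalysed asymmetric 1,4-addition of the B-aryl-9-BBN (Hayashi–Miyaura type) sets the aryl-bearing centre as R and leaves a regio-defined boron enolate, whose aldol addition to 6 occurs anti to the new aryl group to give the 2,3-trans ketone (the carbinol centre forms as a mixture and is erased in step 7).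

Step 6
Reactants: 14 (2R,3R)-2-{hydroxy[2,4,6-tris(methoxymethoxy)phenyl]methyl}-3-[4-(methoxymethoxy)phenyl]cyclopentan-1-one; 8 5,5-dibromo-2-methylpent-2-ene
Product: 19 (2S,3S,4R)-3-{hydroxy[2,4,6-tris(methoxymethoxy)phenyl]methyl}-4-[4-(methoxymethoxy)phenyl]-2-(3-methylbut-2-en-1-yl)cyclohexan-1-one, via lithium alkoxide 15 (not isolated), via lithium carbenoid 16 (not isolated), via dibromo dialkoxide 17 (not isolated), via lithium enolate 18 (not isolated)
Conditions: 14, LiN(SiMe3)2 (1.0 equiv), THF, −78 °C; added to 8 + LiN(i-Pr)2, THF/Et2O, −105 °C; n-BuLi, −105 → −60 °C; AcOH/THF, −78 °C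
Reagents that add atoms: LiN(SiMe3)2 C[Si](C)(C)N([Li])[Si](C)(C)C, LiN(i-Pr)2 CC(C)N([Li])C(C)C and n-butyllithium [Li]CCCC (lithium of 15–18 only; 19 takes only hydrogen from AcOH)
Why: Proposed new method: the prenyl-substituted lithium carbenoid 16 adds to the ketone of 15, Br/Li exchange on the gem-dibromide of 17 gives a β-oxido carbenoid, and loss of LiBr drives a 1,2-shift of the more substituted ring carbon (the one bearing the carbinol side chain, migrating with retention) onto the carbenoid carbon, which expands the ring and places the enolate 18 regiospecifically on the new prenyl-bearing carbon, so that protonation at −78 °C from the face opposite the bulky neighbouring side chain sets the 2,3-cis centre; the closest known reaction type is the β-oxido carbenoid ring enlargement of cycloalkanones with dibromomethyllithium (Nozaki type), not yet shown with a substituted allylic gem-dibromide, next to a free alkoxide, or with stereoselective protonation of the enolate.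

Step 7
Reactants: 19 (2S,3S,4R)-3-{hydroxy[2,4,6-tris(methoxymethoxy)phenyl]methyl}-4-[4-(methoxymethoxy)phenyl]-2-(3-methylbut-2-en-1-yl)cyclohexan-1-one
Product: 20 (2S,3S,4R)-4-[4-(methoxymethoxy)phenyl]-2-(3-methylbut-2-en-1-yl)-3-[2,4,6-tris(methoxymethoxy)benzoyl]cyclohexan-1-one
Conditions: Dess–Martin periodinane, pyridine, CH2Cl2, 0 °C
Reagents that add atoms: none
Why: Dess–Martin oxidation of the secondary benzylic alcohol under pyridine buffering converts both carbinol epimers into one aryl ketone without touching the alkene or the epimerisable 2,3-cis α-centre.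

Step 8
Reactants: 20 (2S,3S,4R)-4-[4-(methoxymethoxy)phenyl]-2-(3-methylbut-2-en-1-yl)-3-[2,4,6-tris(methoxymethoxy)benzoyl]cyclohexan-1-one
Product: 22 (4R,5S,6S)-4-[4-(methoxymethoxy)phenyl]-6-(3-methylbut-2-en-1-yl)-5-[2,4,6-tris(methoxymethoxy)benzoyl]cyclohex-1-en-1-yl trifluoromethanesulfonate, via potassium enolate 21 (not isolated)
Conditions: 20 added to KN(SiMe3)2 (1.1 equiv), THF, −78 °C; PhNTf2, −78 → −20 °C
Reagents that add atoms: KN(SiMe3)2 C[Si](C)(C)N([K])[Si](C)(C)C (potassium of 21); N-phenylbis(trifluoromethanesulfonimide) O=S(=O)(N(c1ccccc1)S(=O)(=O)C(F)(F)F)C(F)(F)F (the CF3SO2 group)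
Why: The bulky amide removes a proton from the unhindered α-CH2 (kinetic enolate formation; the two other α-hydrogens are tertiary and flanked), and O-sulfonylation fixes the enol triflate on that side, which is the future ring double bond.

Step 9
Reactants: 22 (4R,5S,6S)-4-[4-(methoxymethoxy)phenyl]-6-(3-methylbut-2-en-1-yl)-5-[2,4,6-tris(methoxymethoxy)benzoyl]cyclohex-1-en-1-yl trifluoromethanesulfonate
Product: 23 {(1R,2S,6R)-6-[4-(methoxymethoxy)phenyl]-3-methyl-2-(3-methylbut-2-en-1-yl)cyclohex-3-en-1-yl}[2,4,6-tris(methoxymethoxy)phenyl]methanone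
Conditions: MeZnCl, Pd(PPh3)4 (5 mol %), THF, 50 °C
Reagents that add atoms: methylzinc chloride C[Zn]Cl
Why: Negishi cross-coupling of the alkenyl triflate installs the methyl group with the double-bond position retained, and the hindered aryl ketone does not react with the organozinc.

Step 10
Reactants: 23 {(1R,2S,6R)-6-[4-(methoxymethoxy)phenyl]-3-methyl-2-(3-methylbut-2-en-1-yl)cyclohex-3-en-1-yl}[2,4,6-tris(methoxymethoxy)phenyl]methanone
Product: 24 [(1R,2S,6R)-6-(4-hydroxyphenyl)-3-methyl-2-(3-methylbut-2-en-1-yl)cyclohex-3-en-1-yl](2,4,6-trihydroxyphenyl)methanone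
Conditions: HCl (3 M), MeOH, 40 °C
Reagents that add atoms: none
Why: Acid-catalysed transacetalisation with methanol cleaves the four aryl MOM ethers (acetal cleavage) under conditions mild enough for the two trisubstituted alkenes.

**Compound list**
1 | 1,3-bis(methoxymethoxy)benzene | COCOc1cccc(OCOC)c1 | starting material
2 | 2-[3,5-bis(methoxymethoxy)phenyl]-4,4,5,5-tetramethyl-1,3,2-dioxaborolane | COCOc1cc(OCOC)cc(c1)B1OC(C)(C)C(C)(C)O1 | intermediate
3 | 3,5-bis(methoxymethoxy)phenol | COCOc1cc(O)cc(OCOC)c1 | intermediate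
4 | 1,3,5-tris(methoxymethoxy)benzene | COCOc1cc(OCOC)cc(OCOC)c1 | intermediate
5 | [2,4,6-tris(methoxymethoxy)phenyl]lithium | [Li]c1c(OCOC)cc(OCOC)cc1OCOC | intermediate
6 | 2,4,6-tris(methoxymethoxy)benzaldehyde | O=Cc1c(OCOC)cc(OCOC)cc1OCOC | intermediate
7 | 1-bromo-3-methylbut-2-ene (prenyl bromide) | CC(C)=CCBr | starting material
8 | 5,5-dibromo-2-methylpent-2-ene | CC(C)=CCC(Br)Br | intermediate
9 | 1-bromo-4-(methoxymethoxy)benzene | COCOc1ccc(Br)cc1 | starting material
10 | cyclopent-2-en-1-one | O=C1C=CCC1 | starting material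
11 | [4-(methoxymethoxy)phenyl]magnesium bromide | COCOc1ccc([Mg]Br)cc1 | intermediate
12 | 9-[4-(methoxymethoxy)phenyl]-9-borabicyclo[3.3.1]nonane | COCOc1ccc(cc1)B1C2CCCC1CCC2 | intermediate
13 | 9-({(3R)-3-[4-(methoxymethoxy)phenyl]cyclopent-1-en-1-yl}oxy)-9-borabicyclo[3.3.1]nonane | COCOc1ccc(cc1)[C@@H]1CCC(OB2C3CCCC2CCC3)=C1 | intermediate
14 | (2R,3R)-2-{hydroxy[2,4,6-tris(methoxymethoxy)phenyl]methyl}-3-[4-(methoxymethoxy)phenyl]cyclopentan-1-one (2,3-trans; both epimers at the carbinol carbon) | O=C1CC[C@@H](c2ccc(OCOC)cc2)[C@@H]1C(O)c1c(OCOC)cc(OCOC)cc1OCOC | intermediate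
15 | lithium alkoxide of 14 (lithium [(1R,2R)-2-[4-(methoxymethoxy)phenyl]-5-oxocyclopentyl][2,4,6-tris(methoxymethoxy)phenyl]methanolate) | O=C1CC[C@@H](c2ccc(OCOC)cc2)[C@@H]1C(O[Li])c1c(OCOC)cc(OCOC)cc1OCOC | intermediate
16 | (1,1-dibromo-4-methylpent-3-en-1-yl)lithium | CC(C)=CCC([Li])(Br)Br | intermediate
17 | dilithium (2R,3R)-1-(1,1-dibromo-4-methylpent-3-en-1-yl)-3-[4-(methoxymethoxy)phenyl]-2-{oxido[2,4,6-tris(methoxymethoxy)phenyl]methyl}cyclopentan-1-olate (ring carbinol centre unassigned) | CC(C)=CCC(Br)(Br)C1(O[Li])CC[C@@H](c2ccc(OCOC)cc2)[C@@H]1C(O[Li])c1c(OCOC)cc(OCOC)cc1OCOC | intermediate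
18 | dilithium (3S,4R)-4-[4-(methoxymethoxy)phenyl]-2-(3-methylbut-2-en-1-yl)-3-{oxido[2,4,6-tris(methoxymethoxy)phenyl]methyl}cyclohex-1-en-1-olate | CC(C)=CCC1=C(O[Li])CC[C@@H](c2ccc(OCOC)cc2)[C@@H]1C(O[Li])c1c(OCOC)cc(OCOC)cc1OCOC | intermediate
19 | (2S,3S,4R)-3-{hydroxy[2,4,6-tris(methoxymethoxy)phenyl]methyl}-4-[4-(methoxymethoxy)phenyl]-2-(3-methylbut-2-en-1-yl)cyclohexan-1-one (prenyl cis to the side chain, aryl trans to it; both carbinol epimers) | CC(C)=CC[C@@H]1C(=O)CC[C@@H](c2ccc(OCOC)cc2)[C@@H]1C(O)c1c(OCOC)cc(OCOC)cc1OCOC | intermediate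
20 | (2S,3S,4R)-4-[4-(methoxymethoxy)phenyl]-2-(3-methylbut-2-en-1-yl)-3-[2,4,6-tris(methoxymethoxy)benzoyl]cyclohexan-1-one | CC(C)=CC[C@@H]1C(=O)CC[C@@H](c2ccc(OCOC)cc2)[C@@H]1C(=O)c1c(OCOC)cc(OCOC)cc1OCOC | intermediate
21 | potassium (4R,5S,6S)-4-[4-(methoxymethoxy)phenyl]-6-(3-methylbut-2-en-1-yl)-5-[2,4,6-tris(methoxymethoxy)benzoyl]cyclohex-1-en-1-olate | CC(C)=CC[C@@H]1C(O[K])=CC[C@@H](c2ccc(OCOC)cc2)[C@@H]1C(=O)c1c(OCOC)cc(OCOC)cc1OCOC | intermediate
22 | (4R,5S,6S)-4-[4-(methoxymethoxy)phenyl]-6-(3-methylbut-2-en-1-yl)-5-[2,4,6-tris(methoxymethoxy)benzoyl]cyclohex-1-en-1-yl trifluoromethanesulfonate | CC(C)=CC[C@@H]1C(OS(=O)(=O)C(F)(F)F)=CC[C@@H](c2ccc(OCOC)cc2)[C@@H]1C(=O)c1c(OCOC)cc(OCOC)cc1OCOC | intermediate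
23 | {(1R,2S,6R)-6-[4-(methoxymethoxy)phenyl]-3-methyl-2-(3-methylbut-2-en-1-yl)cyclohex-3-en-1-yl}[2,4,6-tris(methoxymethoxy)phenyl]methanone | CC(C)=CC[C@@H]1C(C)=CC[C@@H](c2ccc(OCOC)cc2)[C@@H]1C(=O)c1c(OCOC)cc(OCOC)cc1OCOC | intermediate
24 | [(1R,2S,6R)-6-(4-hydroxyphenyl)-3-methyl-2-(3-methylbut-2-en-1-yl)cyclohex-3-en-1-yl](2,4,6-trihydroxyphenyl)methanone | CC(C)=CC[C@@H]1C(C)=CC[C@@H](c2ccc(O)cc2)[C@@H]1C(=O)c1c(O)cc(O)cc1O | target

**Totals**
Total step count: 10. Longest linear sequence: 9 steps (steps 1, 2, 3, 5, 6, 7, 8, 9, 10).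

**Three steps most likely to fail**

First, step 6, the proposed ring expansion. The CH2 ring carbon could migrate instead of the branched one, the substituted carbenoid could decompose before it adds, or protonation of 18 could give a poor cis:trans ratio. The fallback uses known chemistry, sets out from 14 and 7 and comes back at 19. Chloromethyl 4-methylphenyl sulfoxide is alkylated with 7 (LiN(i-Pr)2, THF, −78 °C) to the 1-chloroalkyl sulfoxide F4. LiN(i-Pr)2 turns F4 into the lithiated sulfoxide F5, which adds to the ketone of 15 (made from 14 as in step 6) and gives, after work-up, the isolable β-hydroxy sulfoxide F6. Treatment with t-BuMgCl and then i-PrMgCl (THF, −78 → 0 °C) effects sulfoxide–magnesium exchange, and the resulting magnesium carbenoid rearranges by the same 1,2-shift to the magnesium enolate F7. AcOH at −78 °C then gives 19. This replaces the one-flask lithium carbenoid by a two-stage sulfoxide homologation with an isolated, purifiable adduct.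

Second, step 5, the tandem arylation–aldol. The borane is made in the flask in the presence of magnesium salts, and 6 is a hindered, electron-rich aldehyde. The fallback sets out from 9 (through 11) and 10 and comes back at 14. ZnCl2 converts 11 into the arylzinc chloride F1. With [RhCl(C2H4)2]2/(R)-BINAP and Me3SiCl in THF at 20 °C, F1 adds to 10 and the enolate is trapped as the (R)-trimethylsilyl enol ether F2, which is isolated. MeLi (THF, 0 °C) releases the regio-defined lithium enolate F3, and addition of 6 at −78 °C gives 14. This is a stepwise lithium-enolate aldol in place of the boron-enolate tandem.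

Third, step 8, the enol triflate. Diketone 20 has three enolisable positions, and the cis prenyl centre can epimerise under base. The fallback sets out from 19 and comes back at 23, with the oxidation postponed so that only one ketone is present during enolate formation. Et3SiOTf/2,6-lutidine gives the triethylsilyl ether F8. KN(SiMe3)2 at −78 °C gives the potassium enolate F9, which PhNTf2 converts into the enol triflate F10. MeZnCl/Pd(PPh3)4 gives the methylcyclohexene F11, Bu4NF gives the alcohol F12, and Dess–Martin periodinane oxidises F12 to 23.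

Further compounds
F1 | step 5 | chloro[4-(methoxymethoxy)phenyl]zinc | COCOc1ccc([Zn]Cl)cc1
F2 | step 5 | trimethyl({(3R)-3-[4-(methoxymethoxy)phenyl]cyclopent-1-en-1-yl}oxy)silane | COCOc1ccc(cc1)[C@@H]1CCC(O[Si](C)(C)C)=C1
F3 | step 5 | lithium (3R)-3-[4-(methoxymethoxy)phenyl]cyclopent-1-en-1-olate | COCOc1ccc(cc1)[C@@H]1CCC(O[Li])=C1
F4 | step 6 | 1-chloro-4-methylpent-3-en-1-yl 4-methylphenyl sulfoxide (diastereomer mixture) | Cc1ccc(cc1)S(=O)C(Cl)CC=C(C)C
F5 | step 6 | [1-chloro-4-methyl-1-(4-methylbenzenesulfinyl)pent-3-en-1-yl]lithium | Cc1ccc(cc1)S(=O)C([Li])(Cl)CC=C(C)C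
F6 | step 6 | (2R,3R)-1-[1-chloro-4-methyl-1-(4-methylbenzenesulfinyl)pent-3-en-1-yl]-2-{hydroxy[2,4,6-tris(methoxymethoxy)phenyl]methyl}-3-[4-(methoxymethoxy)phenyl]cyclopentan-1-ol (other centres as mixtures) | CC(C)=CCC(Cl)(S(=O)c1ccc(C)cc1)C1(O)CC[C@@H](c2ccc(OCOC)cc2)[C@@H]1C(O)c1c(OCOC)cc(OCOC)cc1OCOC
F7 | step 6 | bis(chloromagnesium) (3S,4R)-4-[4-(methoxymethoxy)phenyl]-2-(3-methylbut-2-en-1-yl)-3-{oxido[2,4,6-tris(methoxymethoxy)phenyl]methyl}cyclohex-1-en-1-olate | CC(C)=CCC1=C(O[Mg]Cl)CC[C@@H](c2ccc(OCOC)cc2)[C@@H]1C(O[Mg]Cl)c1c(OCOC)cc(OCOC)cc1OCOC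
F8 | step 8 | triethylsilyl ether of 19 (ring stereochemistry as in 19) | CC(C)=CC[C@@H]1C(=O)CC[C@@H](c2ccc(OCOC)cc2)[C@@H]1C(O[Si](CC)(CC)CC)c1c(OCOC)cc(OCOC)cc1OCOC
F9 | step 8 | potassium enolate of F8 (enolate on the CH2 side) | CC(C)=CC[C@@H]1C(O[K])=CC[C@@H](c2ccc(OCOC)cc2)[C@@H]1C(O[Si](CC)(CC)CC)c1c(OCOC)cc(OCOC)cc1OCOC
F10 | step 8 | (4R,5S,6S)-4-[4-(methoxymethoxy)phenyl]-6-(3-methylbut-2-en-1-yl)-5-{[(triethylsilyl)oxy][2,4,6-tris(methoxymethoxy)phenyl]methyl}cyclohex-1-en-1-yl trifluoromethanesulfonate | CC(C)=CC[C@@H]1C(OS(=O)(=O)C(F)(F)F)=CC[C@@H](c2ccc(OCOC)cc2)[C@@H]1C(O[Si](CC)(CC)CC)c1c(OCOC)cc(OCOC)cc1OCOC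
F11 | step 8 | triethyl({(1R,2S,6R)-6-[4-(methoxymethoxy)phenyl]-3-methyl-2-(3-methylbut-2-en-1-yl)cyclohex-3-en-1-yl}[2,4,6-tris(methoxymethoxy)phenyl]methoxy)silane | CC(C)=CC[C@@H]1C(C)=CC[C@@H](c2ccc(OCOC)cc2)[C@@H]1C(O[Si](CC)(CC)CC)c1c(OCOC)cc(OCOC)cc1OCOC
F12 | step 8 | {(1R,2S,6R)-6-[4-(methoxymethoxy)phenyl]-3-methyl-2-(3-methylbut-2-en-1-yl)cyclohex-3-en-1-yl}[2,4,6-tris(methoxymethoxy)phenyl]methanol | CC(C)=CC[C@@H]1C(C)=CC[C@@H](c2ccc(OCOC)cc2)[C@@H]1C(O)c1c(OCOC)cc(OCOC)cc1OCOC
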